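Ring B is not brought in as an arene but is built on the finished chromone. Disconnecting C1'–C2' and C5'–C6' leads back to a 2-ethynylchromone and a 1-methoxy-3-silyloxybutadiene. A Diels–Alder reaction followed by loss of methanol creates the whole 4-hydroxyphenyl ring in one operation. It exploits that C1' sits on the electron-poor C2 of ring C with the 4'-oxygen para to it. The precursor is 2-ethynyl-3,5,6,7,8-pentamethoxychromone, whose fully substituted ring A and C3 already carry every methoxy group of the target. O5 stays methylated until a final chelation-controlled demethylation.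

Key step: step 7

Remark: the target has no stereocentre; the enaminone double bond of 7 and the sp3 carbon of racemic 15 are transient. O5 is kept as its methyl ether through step 7 so that no acidic phenol meets the acid-labile diene.

Step 1
Reactants: 1 1,2,3,4-tetramethoxybenzene
Product: 4 2,3,4,5-tetramethoxyphenol, via aryllithium 2 (not isolated), via dimethyl arylboronate 3 (not isolated)
Conditions: n-BuLi, TMEDA, THF, 0 → 25 °C; B(OMe)3, −78 → 25 °C; 30% H2O2, 0 → 25 °C
Reagents that add atoms: hydrogen peroxide, OO
Why: Directed ortho-metalation followed by borylation and oxidative boron-to-oxygen migration (a standard one-flask phenol synthesis) can give only the 2,3,4,5-pattern, because the two remaining ring hydrogens of 1 are equivalent and each lies ortho to a methoxy group.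

Step 2
Reactants: 4 2,3,4,5-tetramethoxyphenol
Product: 6 1-(2-hydroxy-3,4,5,6-tetramethoxyphenyl)-2-methoxyethan-1-one, via difluoroboron chelate 5 (not isolated)
Conditions: MeOCH2CO2H, BF3·OEt2 (neat), 80 °C; then aq. MeOH, 60 °C
Reagents that add atoms: methoxyacetic acid, COCC(=O)O
Why: In this BF3-mediated Friedel–Crafts (Fries-type) ortho-acylation of a phenol by a carboxylic acid, the single free ring position of 4 is ortho to the hydroxyl, so regiochemistry is not in question, and the ketone is held as its difluoroboron chelate 5 until hydrolytic work-up.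

Step 3
Reactants: 6 1-(2-hydroxy-3,4,5,6-tetramethoxyphenyl)-2-methoxyethan-1-one
Product: 8 3,5,6,7,8-pentamethoxy-4H-chromen-4-one, via enaminone 7 (not isolated)
Conditions: Me2NCH(OMe)2, toluene, 100 °C; then AcOH, 60 °C
Reagents that add atoms: N,N-dimethylformamide dimethyl acetal, COC(OC)N(C)C
Why: In this enaminone annulation to a chromone, the amide acetal condenses at the α-methoxy methylene of the ketone, and the phenol oxygen then adds to the β-carbon and expels dimethylamine (addition–elimination), closing the pyranone with C2 unsubstituted and the 3-methoxy group in place.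

Step 4
Reactants: 8 3,5,6,7,8-pentamethoxy-4H-chromen-4-one
Product: 10 2-iodo-3,5,6,7,8-pentamethoxy-4H-chromen-4-one, via chromon-2-ylzinc chloride 9 (not isolated)
Conditions: TMPZnCl·LiCl, THF, 0 → 25 °C; then I2, 0 → 25 °C
Reagents that add atoms: iodine, II
Why: Zincation with a hindered amide base followed by iodinolysis should occur at C2, since C2–H is the only sp2 C–H of 8 and is acidified by O1 and the neighbouring 3-methoxy group, while the mild zinc amide does not add to the pyranone.

Step 5
Reactants: 10 2-iodo-3,5,6,7,8-pentamethoxy-4H-chromen-4-one; 11 trimethylsilylacetylene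
Product: 12 3,5,6,7,8-pentamethoxy-2-[(trimethylsilyl)ethynyl]-4H-chromen-4-one
Conditions: Pd(PPh3)2Cl2 (cat.), CuI (cat.), iPr2NEt, THF, 25 °C
Reagents that add atoms: none
Why: In this Sonogashira coupling the C2–I bond of the β-iodo-enone-type iodide should add oxidatively to zerovalent palladium with ease, and a hindered tertiary amine is chosen so that the base cannot displace iodide at C2.

Step 6
Reactants: 12 3,5,6,7,8-pentamethoxy-2-[(trimethylsilyl)ethynyl]-4H-chromen-4-one
Product: 13 2-ethynyl-3,5,6,7,8-pentamethoxy-4H-chromen-4-one
Conditions: TBAF, AcOH, THF, −20 → 0 °C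
Reagents that add atoms: none
Why: Fluoride-induced protodesilylation of the alkynylsilane is buffered with acetic acid so that no alkoxide or free fluoride remains to add to the acceptor alkyne or to C2, and 13 is taken on without storage.

Step 7
Reactants: 13 2-ethynyl-3,5,6,7,8-pentamethoxy-4H-chromen-4-one; 14 (E)-1-methoxy-3-(trimethylsilyloxy)buta-1,3-diene
Product: 17 4'-hydroxy-3,5,6,7,8-pentamethoxyflavone, via cyclohexa-1,4-diene cycloadduct 15 (not isolated), via aryl trimethylsilyl ether 16 (not isolated)
Conditions: 14 (3 equiv), toluene, 110 °C, sealed tube; then 1 M HCl, THF, 25 °C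
Reagents that add atoms: none
Why: A thermal normal-electron-demand Diels–Alder reaction, the benzannulation of 1-alkoxy-3-silyloxybutadienes with acceptor-substituted alkynes, joins the electron-rich diene 14 to the alkyne of 13, whose LUMO is lowered by conjugation through C2=C3 to the C4 carbonyl. Ring B closes as a six-membered carbocycle by a concerted but asynchronous [4+2] cycloaddition in which C5'–C6' (diene C4 to the alkyne CH) forms slightly ahead of C1'–C2' (diene C1 to the internal alkyne carbon). The regioselectivity needed, 4'- and not 3'-oxygenation, follows from pairing the most nucleophilic diene carbon (C4, the CH2 of the silyl enol ether) with the alkyne CH, the remote electrophilic end of the C4=O/C3=C2/C≡C acceptor chain, which places the silyloxy carbon three bonds from C1' on either side. The skipped diene 15 should then lose methanol by 1,4-elimination (the C2' methoxy group and a C5' hydrogen), driven by aromatization, and dilute acid cleaves the aryl silyl ether 16 to the phenol. The single sp3 stereocentre of 15 (C2') forms as a racemate and is erased on aromatization, so no stereocontrol is required. Chemoselectivity is secured because the only other π-bond of the acceptor, C2=C3, is tetrasubstituted and part of the pyranone, and because O5 is methylated, so no phenol is present to protonate the diene.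

Step 8
Reactants: 17 4'-hydroxy-3,5,6,7,8-pentamethoxyflavone
Product: 19 calycopterin (4',5-dihydroxy-3,6,7,8-tetramethoxyflavone), via dichloroboron chelate 18 (not isolated)
Conditions: BCl3 (3 equiv), CH2Cl2, −78 → 0 °C; then H2O
Reagents that add atoms: none
Why: In this chelation-controlled Lewis-acid ether cleavage, boron bound to the C4 carbonyl oxygen forms a six-membered chelate only with the peri 5-oxygen and so activates that one methyl group for chloride attack, while the 3-, 6-, 7- and 8-methyl ethers lack this activation at low temperature and the 4'-borate is hydrolysed on work-up.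

Compound list
1 | 1,2,3,4-tetramethoxybenzene | COc1ccc(OC)c(OC)c1OC | starting material
2 | (2,3,4,5-tetramethoxyphenyl)lithium | [Li]c1cc(OC)c(OC)c(OC)c1OC | intermediate
3 | dimethyl (2,3,4,5-tetramethoxyphenyl)boronate | COB(OC)c1cc(OC)c(OC)c(OC)c1OC | intermediate
4 | 2,3,4,5-tetramethoxyphenol | COc1cc(O)c(OC)c(OC)c1OC | intermediate
5 | difluoroboron chelate of ketone 6 (boron bridging the phenol oxygen and the ketone oxygen) | COCC1=[O+][B-](F)(F)Oc2c(OC)c(OC)c(OC)c(OC)c12 | intermediate
6 | 1-(2-hydroxy-3,4,5,6-tetramethoxyphenyl)-2-methoxyethan-1-one | COCC(=O)c1c(O)c(OC)c(OC)c(OC)c1OC | intermediate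
7 | (Z)-3-(dimethylamino)-1-(2-hydroxy-3,4,5,6-tetramethoxyphenyl)-2-methoxyprop-2-en-1-one (geometry of no consequence) | CN(C)/C=C(\OC)C(=O)c1c(O)c(OC)c(OC)c(OC)c1OC | intermediate
8 | 3,5,6,7,8-pentamethoxy-4H-chromen-4-one | COc1coc2c(OC)c(OC)c(OC)c(OC)c2c1=O | intermediate
9 | chloro(3,5,6,7,8-pentamethoxy-4-oxo-4H-chromen-2-yl)zinc | COc1c([Zn]Cl)oc2c(OC)c(OC)c(OC)c(OC)c2c1=O | intermediate
10 | 2-iodo-3,5,6,7,8-pentamethoxy-4H-chromen-4-one | COc1c(I)oc2c(OC)c(OC)c(OC)c(OC)c2c1=O | intermediate
11 | trimethylsilylacetylene | C#C[Si](C)(C)C | starting material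
12 | 3,5,6,7,8-pentamethoxy-2-[(trimethylsilyl)ethynyl]-4H-chromen-4-one | COc1c(C#C[Si](C)(C)C)oc2c(OC)c(OC)c(OC)c(OC)c2c1=O | intermediate
13 | 2-ethynyl-3,5,6,7,8-pentamethoxy-4H-chromen-4-one | C#Cc1oc2c(OC)c(OC)c(OC)c(OC)c2c(=O)c1OC | intermediate
14 | (E)-1-methoxy-3-(trimethylsilyloxy)buta-1,3-diene | CO/C=C/C(=C)O[Si](C)(C)C | starting material
15 | 3,5,6,7,8-pentamethoxy-2-[6-methoxy-4-(trimethylsilyloxy)cyclohexa-1,4-dien-1-yl]-4H-chromen-4-one (racemic) | COC1C=C(O[Si](C)(C)C)CC=C1c1oc2c(OC)c(OC)c(OC)c(OC)c2c(=O)c1OC | intermediate
16 | 3,5,6,7,8-pentamethoxy-2-[4-(trimethylsilyloxy)phenyl]-4H-chromen-4-one | COc1c(-c2ccc(O[Si](C)(C)C)cc2)oc2c(OC)c(OC)c(OC)c(OC)c2c1=O | intermediate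
17 | 4'-hydroxy-3,5,6,7,8-pentamethoxyflavone | COc1c(OC)c(OC)c2c(=O)c(OC)c(-c3ccc(O)cc3)oc2c1OC | intermediate
18 | dichloroboron chelate bridging O5 and the C4 carbonyl oxygen of the 3,6,7,8-tetramethoxyflavone, with the 4'-oxygen as its dichloroborate | COc1c(OC)c3O[B-](Cl)(Cl)[O+]=C4C(OC)=C(c5ccc(OB(Cl)Cl)cc5)Oc(c34)c1OC | intermediate
19 | calycopterin, 4',5-dihydroxy-3,6,7,8-tetramethoxyflavone | COc1c(OC)c(O)c2c(=O)c(OC)c(-c3ccc(O)cc3)oc2c1OC | target

Total step count: 8. Longest linear sequence: 8 steps (1 to 19); 11 and 14 are bought.

Steps most likely to fail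

Step 7. The alkyne is activated only through the C2=C3 bond, so the cycloaddition may be slow enough for thermal loss of the diene or oligomerization of the terminal alkyne to overtake ring formation. In that case ring B would be brought in intact. Setting out from iodide 10, a Suzuki–Miyaura coupling with 4-hydroxyphenylboronic acid (Pd(PPh3)4, K3PO4, dioxane/H2O, 80 °C) should give 17 directly, and the route is rejoined at 17 before step 8. No compound outside the list is made (F0).

Step 4. Deprotonation at C2 may remain incomplete, or the amide base may add to the pyranone and open it, and the labile C2–I bond may be lost on work-up. The C2 carbon would then be built in during ring closure instead of by C–H functionalization. Setting out from ketone 6, a Kostanecki–Robinson reaction (Ac2O, NaOAc, 170 °C) should give 2-methyl-3,5,6,7,8-pentamethoxy-4H-chromen-4-one F1. Oxidation of its activated methyl group with SeO2 (dioxane, 100 °C) should give 3,5,6,7,8-pentamethoxy-4-oxo-4H-chromene-2-carbaldehyde F2. Colvin homologation with lithiated trimethylsilyldiazomethane (Me3SiCHN2, LiN(iPr)2, THF, −78 → 0 °C) should then give the alkyne, and the route is rejoined at 13 before the key step.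

Step 2. C-acylation at the crowded last ring position may stall at the aryl ester, or the Lewis acid may begin to cleave methyl ethers on prolonged heating. The acyl group would then be introduced by an anionic route. Setting out from phenol 4, protection (MOMCl, iPr2NEt, CH2Cl2) should give 1,2,3,4-tetramethoxy-5-(methoxymethoxy)benzene F3. Ortho-lithiation between the two oxygen substituents (n-BuLi, THF, 0 °C) should give [2-(methoxymethoxy)-3,4,5,6-tetramethoxyphenyl]lithium F4. Acylation of F4 with N,2-dimethoxy-N-methylacetamide should give 2-methoxy-1-[2-(methoxymethoxy)-3,4,5,6-tetramethoxyphenyl]ethan-1-one F5. Acetal cleavage (HCl, MeOH, 25 °C) then rejoins the route at 6.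

Further compounds
F0 | step 7 | none | none
F1 | step 4 | 2-methyl-3,5,6,7,8-pentamethoxy-4H-chromen-4-one | COc1c(C)oc2c(OC)c(OC)c(OC)c(OC)c2c1=O
F2 | step 4 | 3,5,6,7,8-pentamethoxy-4-oxo-4H-chromene-2-carbaldehyde | COc1c(C=O)oc2c(OC)c(OC)c(OC)c(OC)c2c1=O
F3 | step 2 | 1,2,3,4-tetramethoxy-5-(methoxymethoxy)benzene | COCOc1cc(OC)c(OC)c(OC)c1OC
F4 | step 2 | [2-(methoxymethoxy)-3,4,5,6-tetramethoxyphenyl]lithium | [Li]c1c(OCOC)c(OC)c(OC)c(OC)c1OC
F5 | step 2 | 2-methoxy-1-[2-(methoxymethoxy)-3,4,5,6-tetramethoxyphenyl]ethan-1-one | COCOc1c(C(=O)COC)c(OC)c(OC)c(OC)c1OC
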